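**Retrosynthetic overview**

- The strategy rests on ring A: the carboxyl-bearing carbon C1 lies between C2 (methoxy) and C6 (aryloxy), so C1 and C6 can be read as the two carbons of the triple bond of a 3-methoxybenzyne that already carries the (S) side chain at C3.
- Key disconnection, made last: the C6–O diaryl ether bond and the C1–CO2H bond are cut together, giving an ortho-silyl aryl triflate of ring A, the ring B phenoxide and CO2.
- Ring A silyl triflate: from 4-hydroxy-2-methoxybenzaldehyde by isobutyl Grignard addition, oxidation, CBS reduction (sets S), O-silylation, carbamate-directed C-silylation between the two ring oxygens, and carbamate-to-triflate exchange.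
- Ring B phenol: from creosol by ortho-formylation, methyl-to-benzyl exchange on the catechol oxygen, reduction and O-silylation.
- No ring is formed at any stage (both benzene rings are bought in); after the coupling, hydrogenolysis and fluoride desilylation release the target.

Key step: step 13

Remark: the ring B phenoxide is used as its potassium salt (KH, 18-crown-6) in THF, so that the key step contains no proton donor; all reagents named are assumed to be commercially available.

**Route**

Step 1
Reactants: 1 4-hydroxy-2-methoxybenzaldehyde; 2 isobutylmagnesium bromide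
Product: 3 rac-1-(4-hydroxy-2-methoxyphenyl)-3-methylbutan-1-ol
Conditions: i-BuMgBr (3 equiv), THF, 0 °C → rt; aq. NH4Cl
Reagents that add atoms: isobutylmagnesium bromide (2), CC(C)C[Mg]Br
Why: Grignard addition to the aldehyde, in which the first equivalent only deprotonates the phenol and further reagent adds to the carbonyl carbon; the new centre is formed as a racemate because it is erased in step 2.

Step 2
Reactants: 3 rac-1-(4-hydroxy-2-methoxyphenyl)-3-methylbutan-1-ol
Product: 4 1-(4-hydroxy-2-methoxyphenyl)-3-methylbutan-1-one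
Conditions: DDQ (1.1 equiv), 1,4-dioxane, rt
Reagents that add atoms: none
Why: DDQ dehydrogenation of a 4-hydroxybenzylic alcohol, in which the para hydroxyl assists hydride abstraction from the benzylic carbon, should give the aryl ketone without harming the free phenol.

Step 3
Reactants: 4 1-(4-hydroxy-2-methoxyphenyl)-3-methylbutan-1-one
Product: 5 3-methoxy-4-(3-methylbutanoyl)phenyl N-isopropylcarbamate
Conditions: i-PrNCO, Et3N (cat.), CH2Cl2, rt
Reagents that add atoms: isopropyl isocyanate, CC(C)N=C=O
Why: Base-catalysed addition of the acidic phenol to the isocyanate (O-carbamoylation) installs a carbamate that later acts as directing group and is removable under mild E1cB conditions.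

Step 4
Reactants: 5 3-methoxy-4-(3-methylbutanoyl)phenyl N-isopropylcarbamate
Product: 6 4-[(1S)-1-hydroxy-3-methylbutyl]-3-methoxyphenyl N-isopropylcarbamate
Conditions: (R)-2-methyl-CBS-oxazaborolidine (15 mol %), BH3·SMe2, THF, –20 °C; MeOH
Reagents that add atoms: none
Why: Corey–Bakshi–Shibata reduction, in which the (R)-oxazaborolidine–borane complex binds the ketone with the large aryl group turned away from the catalyst and delivers hydride to one face, should set the (S)-carbinol centre under catalyst control (by analogy with aryl alkyl ketones), the carbamate being inert to borane at this temperature.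

Step 5
Reactants: 6 4-[(1S)-1-hydroxy-3-methylbutyl]-3-methoxyphenyl N-isopropylcarbamate
Product: 7 4-[(1S)-1-(tert-butyldimethylsilyloxy)-3-methylbutyl]-3-methoxyphenyl N-isopropylcarbamate
Conditions: TBSCl, imidazole, DMF, rt
Reagents that add atoms: tert-butyldimethylsilyl chloride, CC(C)(C)[Si](C)(C)Cl
Why: Silyl ether formation with imidazole-activated TBSCl protects the secondary benzylic alcohol without touching the C–O bond of the stereocentre, imidazole being too weak a base to trigger loss of the carbamate.

Step 6
Reactants: 7 4-[(1S)-1-(tert-butyldimethylsilyloxy)-3-methylbutyl]-3-methoxyphenyl N-isopropylcarbamate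
Product: 11 4-[(1S)-1-(tert-butyldimethylsilyloxy)-3-methylbutyl]-3-methoxy-2-(trimethylsilyl)phenyl N-isopropylcarbamate, via N-silyl carbamate 8 (not isolated), via aryllithium 9 (not isolated), via N-silyl C-silyl carbamate 10 (not isolated)
Conditions: TBSOTf, TMEDA, Et2O, 0 °C → rt; n-BuLi, TMEDA, –78 °C; TMSCl, –78 °C → rt; aq. NaHSO4
Reagents that add atoms: chlorotrimethylsilane, C[Si](C)(C)Cl
Why: Directed ortho-metalation, in which in situ N-silylation masks the carbamate N–H, n-BuLi/TMEDA removes the ring proton flanked by the carbamate oxygen and the methoxy group (the doubly activated site), TMSCl traps the aryllithium at –78 °C before any anionic Fries shift, and the acidic work-up strips the N-silyl group.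

Step 7
Reactants: 11 4-[(1S)-1-(tert-butyldimethylsilyloxy)-3-methylbutyl]-3-methoxy-2-(trimethylsilyl)phenyl N-isopropylcarbamate
Product: 13 4-[(1S)-1-(tert-butyldimethylsilyloxy)-3-methylbutyl]-3-methoxy-2-(trimethylsilyl)phenyl trifluoromethanesulfonate, via silyl phenol 12 (not isolated)
Conditions: DBU, Et2NH, MeCN, 40 °C; then PhNTf2, rt
Reagents that add atoms: N-phenylbis(trifluoromethanesulfonimide), O=S(=O)(N(c1ccccc1)S(=O)(=O)C(F)(F)F)C(F)(F)F
Why: E1cB cleavage of the N-monoalkyl carbamate (DBU removes the N–H, isopropyl isocyanate is expelled and scavenged by Et2NH as a urea) gives the phenoxide, which is O-sulfonylated in the same flask by PhNTf2 under conditions that leave the aryl–silicon bond and the silyl ether intact.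

Step 8
Reactants: 14 creosol (2-methoxy-4-methylphenol)
Product: 15 2-hydroxy-3-methoxy-5-methylbenzaldehyde
Conditions: MgCl2, Et3N, (CH2O)n, MeCN, reflux; aq. HCl
Reagents that add atoms: paraformaldehyde (as formaldehyde), C=O
Why: Magnesium-mediated ortho-formylation of a phenol (Casnati–Skattebøl reaction), in which the magnesium phenoxide delivers formaldehyde to the only free ortho position and a second formaldehyde oxidises the hydroxymethyl intermediate to the aldehyde.

Step 9
Reactants: 15 2-hydroxy-3-methoxy-5-methylbenzaldehyde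
Product: 16 2,3-dihydroxy-5-methylbenzaldehyde
Conditions: BBr3, CH2Cl2, –78 → 0 °C; H2O
Reagents that add atoms: none
Why: Lewis acid ether cleavage, in which BBr3 coordinates the methoxy oxygen and bromide removes the methyl group in an SN2 step, frees the catechol while the aldehyde and the aryl methyl group are unaffected.

Step 10
Reactants: 16 2,3-dihydroxy-5-methylbenzaldehyde
Product: 18 3-(benzyloxy)-2-hydroxy-5-methylbenzaldehyde, via disodium catecholate 17 (not isolated)
Conditions: NaH (2.2 equiv), DMSO, rt; BnBr (1.0 equiv); aq. NH4Cl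
Reagents that add atoms: benzyl bromide, BrCc1ccccc1
Why: Regioselective Williamson etherification through the dianion, in which the C2 phenoxide is delocalised into and chelated by the ortho formyl group so that one equivalent of benzyl bromide alkylates the more nucleophilic C3 oxygen.

Step 11
Reactants: 18 3-(benzyloxy)-2-hydroxy-5-methylbenzaldehyde
Product: 19 2-(benzyloxy)-6-(hydroxymethyl)-4-methylphenol
Conditions: NaBH4, MeOH, 0 °C
Reagents that add atoms: none
Why: Hydride reduction of the aldehyde by NaBH4 gives the primary benzylic alcohol and leaves the benzyl ether and the phenol untouched.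

Step 12
Reactants: 19 2-(benzyloxy)-6-(hydroxymethyl)-4-methylphenol
Product: 20 2-(benzyloxy)-6-[(tert-butyldimethylsilyloxy)methyl]-4-methylphenol
Conditions: TBSCl (1.05 equiv), imidazole, CH2Cl2, 0 °C
Reagents that add atoms: tert-butyldimethylsilyl chloride, CC(C)(C)[Si](C)(C)Cl
Why: Chemoselective silylation, in which the primary benzylic alcohol reacts with imidazole-activated TBSCl faster than the hydrogen-bonded phenol flanked by two ortho substituents, should give the mono-silyl ether with the phenol free.

Step 13
Reactants: 13 4-[(1S)-1-(tert-butyldimethylsilyloxy)-3-methylbutyl]-3-methoxy-2-(trimethylsilyl)phenyl trifluoromethanesulfonate; 20 2-(benzyloxy)-6-[(tert-butyldimethylsilyloxy)methyl]-4-methylphenol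
Product: 24 6-[2-(benzyloxy)-6-{[(tert-butyldimethylsilyl)oxy]methyl}-4-methylphenoxy]-3-[(1S)-1-(tert-butyldimethylsilyloxy)-3-methylbutyl]-2-methoxybenzoic acid, via potassium phenoxide 21 (not isolated), via aryne 22 (not isolated), via arylpotassium 23 (not isolated)
Conditions: 20 (1.3 equiv), KH, THF, 0 °C; then KF, 18-crown-6, CO2 (1 atm), slow addition of 13, THF, 0 °C → rt; cold aq. KHSO4
Reagents that add atoms: carbon dioxide, O=C=O
Why: Proposed new method: fluoride attacks the trimethylsilyl group of 13 and triflate departs to give aryne 22 with its triple bond between C1 and C6 of ring A, phenoxide 21 adds through oxygen at C6 to form the diaryl ether bond, and the resulting C1 arylpotassium 23 adds to CO2 to form the C1–carboxyl bond, the acid being released on work-up. The closest known reaction types are the three-component coupling of arynes, nitrogen nucleophiles and CO2 to anthranilic acid derivatives and the O-arylation of phenols by silyl triflate-derived arynes; joining a phenoxide, an aryne and CO2 in one operation is not established. No ring closes and no stereocentre is formed, and the (S)-silyl ether centre on the C3 side chain is remote from the reacting carbons. The step needs O-attack at C6 with the carbanion at C1, which the C2 methoxy group should secure by distorting the aryne and stabilising inductively the negative charge that develops on the adjacent carbon. It also needs carboxylation to outrun protonation, which is addressed by a preformed phenoxide (no O–H), THF instead of acetonitrile and a CO2-saturated solution, and O- instead of C-arylation, which is addressed because both ortho positions and the para position of ring B are substituted. The hindered 2,6-disubstituted phenoxide should still add because the aryne carbon is unhindered and strongly electrophilic, while its reversible CO2 adduct and the carboxylate product are much weaker nucleophiles.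

Step 14
Reactants: 24 6-[2-(benzyloxy)-6-{[(tert-butyldimethylsilyl)oxy]methyl}-4-methylphenoxy]-3-[(1S)-1-(tert-butyldimethylsilyloxy)-3-methylbutyl]-2-methoxybenzoic acid
Product: 25 3-[(1S)-1-(tert-butyldimethylsilyloxy)-3-methylbutyl]-6-[2-{[(tert-butyldimethylsilyl)oxy]methyl}-6-hydroxy-4-methylphenoxy]-2-methoxybenzoic acid
Conditions: H2 (1 atm), Pd/C (palladium metal on carbon), EtOAc, rt
Reagents that add atoms: none
Why: Catalytic hydrogenolysis of the aryl benzyl ether over Pd/C should be much faster in ethyl acetate than hydrogenolysis of the two silyl-protected benzylic C–O bonds, and the reaction is stopped after uptake of one equivalent of hydrogen.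

Step 15
Reactants: 25 3-[(1S)-1-(tert-butyldimethylsilyloxy)-3-methylbutyl]-6-[2-{[(tert-butyldimethylsilyl)oxy]methyl}-6-hydroxy-4-methylphenoxy]-2-methoxybenzoic acid
Product: 26 3-[(1S)-1-hydroxy-3-methylbutyl]-6-[2-hydroxy-6-(hydroxymethyl)-4-methylphenoxy]-2-methoxybenzoic acid (target, CNP0221397.1)
Conditions: TBAF (excess), THF, 0 °C → rt; aq. NH4Cl
Reagents that add atoms: none
Why: Fluoride-mediated desilylation, driven by formation of Si–F bonds, releases both hydroxyl groups under basic, non-ionising conditions, so the electron-rich benzylic (S)-centre should not racemise through a benzylic cation.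

**Compound list**

1 | 4-hydroxy-2-methoxybenzaldehyde | COc1cc(O)ccc1C=O | starting material
2 | isobutylmagnesium bromide | CC(C)C[Mg]Br | starting material
3 | rac-1-(4-hydroxy-2-methoxyphenyl)-3-methylbutan-1-ol | COc1cc(O)ccc1C(O)CC(C)C | intermediate
4 | 1-(4-hydroxy-2-methoxyphenyl)-3-methylbutan-1-one | COc1cc(O)ccc1C(=O)CC(C)C | intermediate
5 | 3-methoxy-4-(3-methylbutanoyl)phenyl N-isopropylcarbamate | COc1cc(OC(=O)NC(C)C)ccc1C(=O)CC(C)C | intermediate
6 | 4-[(1S)-1-hydroxy-3-methylbutyl]-3-methoxyphenyl N-isopropylcarbamate | COc1cc(OC(=O)NC(C)C)ccc1[C@@H](O)CC(C)C | intermediate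
7 | 4-[(1S)-1-(tert-butyldimethylsilyloxy)-3-methylbutyl]-3-methoxyphenyl N-isopropylcarbamate | COc1cc(OC(=O)NC(C)C)ccc1[C@@H](O[Si](C)(C)C(C)(C)C)CC(C)C | intermediate
8 | 4-[(1S)-1-(tert-butyldimethylsilyloxy)-3-methylbutyl]-3-methoxyphenyl N-(tert-butyldimethylsilyl)-N-isopropylcarbamate | COc1cc(OC(=O)N(C(C)C)[Si](C)(C)C(C)(C)C)ccc1[C@@H](O[Si](C)(C)C(C)(C)C)CC(C)C | intermediate
9 | 2-lithio derivative of 8 (lithium on the ring carbon between the methoxy and carbamate oxygens) | COc1c([Li])c(OC(=O)N(C(C)C)[Si](C)(C)C(C)(C)C)ccc1[C@@H](O[Si](C)(C)C(C)(C)C)CC(C)C | intermediate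
10 | 4-[(1S)-1-(tert-butyldimethylsilyloxy)-3-methylbutyl]-3-methoxy-2-(trimethylsilyl)phenyl N-(tert-butyldimethylsilyl)-N-isopropylcarbamate | COc1c([Si](C)(C)C)c(OC(=O)N(C(C)C)[Si](C)(C)C(C)(C)C)ccc1[C@@H](O[Si](C)(C)C(C)(C)C)CC(C)C | intermediate
11 | 4-[(1S)-1-(tert-butyldimethylsilyloxy)-3-methylbutyl]-3-methoxy-2-(trimethylsilyl)phenyl N-isopropylcarbamate | COc1c([Si](C)(C)C)c(OC(=O)NC(C)C)ccc1[C@@H](O[Si](C)(C)C(C)(C)C)CC(C)C | intermediate
12 | 4-[(1S)-1-(tert-butyldimethylsilyloxy)-3-methylbutyl]-3-methoxy-2-(trimethylsilyl)phenol | COc1c([Si](C)(C)C)c(O)ccc1[C@@H](O[Si](C)(C)C(C)(C)C)CC(C)C | intermediate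
13 | 4-[(1S)-1-(tert-butyldimethylsilyloxy)-3-methylbutyl]-3-methoxy-2-(trimethylsilyl)phenyl trifluoromethanesulfonate | COc1c([C@@H](O[Si](C)(C)C(C)(C)C)CC(C)C)ccc(OS(=O)(=O)C(F)(F)F)c1[Si](C)(C)C | intermediate
14 | creosol (2-methoxy-4-methylphenol) | COc1cc(C)ccc1O | starting material
15 | 2-hydroxy-3-methoxy-5-methylbenzaldehyde | COc1cc(C)cc(C=O)c1O | intermediate
16 | 2,3-dihydroxy-5-methylbenzaldehyde | Oc1cc(C)cc(C=O)c1O | intermediate
17 | disodium 3-formyl-5-methylbenzene-1,2-diolate | [Na+].[Na+].[O-]c1cc(C)cc(C=O)c1[O-] | intermediate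
18 | 3-(benzyloxy)-2-hydroxy-5-methylbenzaldehyde | O=Cc1cc(C)cc(OCc2ccccc2)c1O | intermediate
19 | 2-(benzyloxy)-6-(hydroxymethyl)-4-methylphenol | OCc1cc(C)cc(OCc2ccccc2)c1O | intermediate
20 | 2-(benzyloxy)-6-[(tert-butyldimethylsilyloxy)methyl]-4-methylphenol | Oc1c(OCc2ccccc2)cc(C)cc1CO[Si](C)(C)C(C)(C)C | intermediate
21 | potassium 2-(benzyloxy)-6-[(tert-butyldimethylsilyloxy)methyl]-4-methylphenoxide | [K+].[O-]c1c(OCc2ccccc2)cc(C)cc1CO[Si](C)(C)C(C)(C)C | intermediate
22 | 4-[(1S)-1-(tert-butyldimethylsilyloxy)-3-methylbutyl]-3-methoxybenzyne (triple bond between C1 and C6 of ring A) | COC1=C([C@@H](O[Si](C)(C)C(C)(C)C)CC(C)C)C=CC#C1 | intermediate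
23 | {6-[2-(benzyloxy)-6-{[(tert-butyldimethylsilyl)oxy]methyl}-4-methylphenoxy]-3-[(1S)-1-(tert-butyldimethylsilyloxy)-3-methylbutyl]-2-methoxyphenyl}potassium | COc1c([C@@H](O[Si](C)(C)C(C)(C)C)CC(C)C)ccc(Oc2c(OCc3ccccc3)cc(C)cc2CO[Si](C)(C)C(C)(C)C)c1[K] | intermediate
24 | 6-[2-(benzyloxy)-6-{[(tert-butyldimethylsilyl)oxy]methyl}-4-methylphenoxy]-3-[(1S)-1-(tert-butyldimethylsilyloxy)-3-methylbutyl]-2-methoxybenzoic acid | COc1c([C@@H](O[Si](C)(C)C(C)(C)C)CC(C)C)ccc(Oc2c(OCc3ccccc3)cc(C)cc2CO[Si](C)(C)C(C)(C)C)c1C(=O)O | intermediate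
25 | 3-[(1S)-1-(tert-butyldimethylsilyloxy)-3-methylbutyl]-6-[2-{[(tert-butyldimethylsilyl)oxy]methyl}-6-hydroxy-4-methylphenoxy]-2-methoxybenzoic acid | COc1c([C@@H](O[Si](C)(C)C(C)(C)C)CC(C)C)ccc(Oc2c(O)cc(C)cc2CO[Si](C)(C)C(C)(C)C)c1C(=O)O | intermediate
26 | 3-[(1S)-1-hydroxy-3-methylbutyl]-6-[2-hydroxy-6-(hydroxymethyl)-4-methylphenoxy]-2-methoxybenzoic acid | COc1c([C@@H](O)CC(C)C)ccc(Oc2c(O)cc(C)cc2CO)c1C(=O)O | target

**Step count**

Total step count: 15 (ring A branch steps 1–7, ring B branch steps 8–12, coupling and endgame steps 13–15).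
Longest linear sequence: 10 steps (steps 1–7, then 13–15).

**Steps most likely to fail**

Step 13 (proposed new method). Several processes could defeat it:
- the C1 aryl anion may be protonated before it captures CO2, either by adventitious water or by internal transfer of a benzylic proton from ring B;
- the phenoxide may be held back as its CO2 adduct or may attack the sulfonyl sulfur of the triflate;
- fluoride may slowly remove a silyl ether, whose alkoxide would then compete for the aryne.

The fallback uses known chemistry and sets out from 13 and 20. Aryne O-arylation of the neutral phenol (CsF, MeCN, rt), in which the phenol O–H protonates the aryl anion, should give the diaryl ether without the carboxyl group, 1-[2-(benzyloxy)-6-{[(tert-butyldimethylsilyl)oxy]methyl}-4-methylphenoxy]-4-[(1S)-1-(tert-butyldimethylsilyloxy)-3-methylbutyl]-3-methoxybenzene F1. Directed ortho-lithiation of F1 at the ring position flanked by the methoxy and aryloxy oxygens (n-BuLi, TMEDA, THF, –20 → 0 °C) should give the C1 aryllithium F2, which is quenched with CO2 and acidified. The fallback comes back to the route at 24.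

Step 6. Metalation may occur at the benzylic C–H that carries the silyloxy group, or at the other position ortho to the carbamate, instead of between the two oxygens, since the methoxy group is crowded by the neighbouring side chain. Incomplete N-silylation would also let the base expel the carbamate. The fallback sets out from 4 and changes both the directing group and the state of the benzylic oxygen:
- carbamoylation with ClCONEt2 (K2CO3, MeCN, reflux) gives 3-methoxy-4-(3-methylbutanoyl)phenyl N,N-diethylcarbamate F3;
- CBS reduction as in step 4 gives 4-[(1S)-1-hydroxy-3-methylbutyl]-3-methoxyphenyl N,N-diethylcarbamate F4;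
- s-BuLi (2.2 equiv), TMEDA, THF, –78 °C forms the lithium alkoxide, which makes the benzylic C–H non-acidic, and then the ring lithium compound F5 between the two oxygens;
- TMSCl gives the O,C-bis(trimethylsilyl) compound F6, whose O–silyl group is lost on mild acidic work-up to give 4-[(1S)-1-hydroxy-3-methylbutyl]-3-methoxy-2-(trimethylsilyl)phenyl N,N-diethylcarbamate F7;
- TBSCl, imidazole, DMF gives the silyl ether F8;
- LiAlH4, THF, 0 °C → rt cleaves the diethylcarbamate reductively.

The fallback comes back to the route at 12, which is triflated with PhNTf2 and DBU as in the second half of step 7 to give 13.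

Step 1. The magnesium phenoxide formed first deactivates the aldehyde, so addition may be slow and β-hydride transfer from the isobutyl Grignard reagent (reduction to the benzyl alcohol) may compete. The 4-hydroxybenzylic alcohol may also ionise to a quinone methide and oligomerise during isolation. The fallback sets out from 1 and masks the phenol:
- TBSCl, imidazole, DMF gives 4-(tert-butyldimethylsilyloxy)-2-methoxybenzaldehyde F9;
- i-BuMgBr, THF, –78 → 0 °C gives rac-1-[4-(tert-butyldimethylsilyloxy)-2-methoxyphenyl]-3-methylbutan-1-ol F10;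
- Dess–Martin periodinane, CH2Cl2, rt gives 1-[4-(tert-butyldimethylsilyloxy)-2-methoxyphenyl]-3-methylbutan-1-one F11;
- TBAF, THF, 0 °C removes the aryl silyl ether.

The fallback comes back to the route at 4.

**Further compounds**

F1 | step 13 | 1-[2-(benzyloxy)-6-{[(tert-butyldimethylsilyl)oxy]methyl}-4-methylphenoxy]-4-[(1S)-1-(tert-butyldimethylsilyloxy)-3-methylbutyl]-3-methoxybenzene | COc1cc(Oc2c(OCc3ccccc3)cc(C)cc2CO[Si](C)(C)C(C)(C)C)ccc1[C@@H](O[Si](C)(C)C(C)(C)C)CC(C)C
F2 | step 13 | C1 aryllithium derived from F1 (lithium between the methoxy and aryloxy oxygens) | COc1c([Li])c(Oc2c(OCc3ccccc3)cc(C)cc2CO[Si](C)(C)C(C)(C)C)ccc1[C@@H](O[Si](C)(C)C(C)(C)C)CC(C)C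
F3 | step 6 | 3-methoxy-4-(3-methylbutanoyl)phenyl N,N-diethylcarbamate | CCN(CC)C(=O)Oc1ccc(C(=O)CC(C)C)c(OC)c1
F4 | step 6 | 4-[(1S)-1-hydroxy-3-methylbutyl]-3-methoxyphenyl N,N-diethylcarbamate | CCN(CC)C(=O)Oc1ccc([C@@H](O)CC(C)C)c(OC)c1
F5 | step 6 | dilithio derivative of F4 (lithium alkoxide, ring lithium between the two oxygens) | CCN(CC)C(=O)Oc1ccc([C@@H](O[Li])CC(C)C)c(OC)c1[Li]
F6 | step 6 | 3-methoxy-2-(trimethylsilyl)-4-[(1S)-3-methyl-1-(trimethylsilyloxy)butyl]phenyl N,N-diethylcarbamate | CCN(CC)C(=O)Oc1ccc([C@@H](O[Si](C)(C)C)CC(C)C)c(OC)c1[Si](C)(C)C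
F7 | step 6 | 4-[(1S)-1-hydroxy-3-methylbutyl]-3-methoxy-2-(trimethylsilyl)phenyl N,N-diethylcarbamate | CCN(CC)C(=O)Oc1ccc([C@@H](O)CC(C)C)c(OC)c1[Si](C)(C)C
F8 | step 6 | 4-[(1S)-1-(tert-butyldimethylsilyloxy)-3-methylbutyl]-3-methoxy-2-(trimethylsilyl)phenyl N,N-diethylcarbamate | CCN(CC)C(=O)Oc1ccc([C@@H](O[Si](C)(C)C(C)(C)C)CC(C)C)c(OC)c1[Si](C)(C)C
F9 | step 1 | 4-(tert-butyldimethylsilyloxy)-2-methoxybenzaldehyde | COc1cc(O[Si](C)(C)C(C)(C)C)ccc1C=O
F10 | step 1 | rac-1-[4-(tert-butyldimethylsilyloxy)-2-methoxyphenyl]-3-methylbutan-1-ol | COc1cc(O[Si](C)(C)C(C)(C)C)ccc1C(O)CC(C)C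
F11 | step 1 | 1-[4-(tert-butyldimethylsilyloxy)-2-methoxyphenyl]-3-methylbutan-1-one | COc1cc(O[Si](C)(C)C(C)(C)C)ccc1C(=O)CC(C)C
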